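## Retrosynthetic overview

1. Pestalone E comes from its tris-MOM ether by acid removal of the three acetal groups.
2. The tris-MOM ether comes from joining the two rings through the ring B aryl–O bond: the oxygen of a ring A α-amino alkoxide (aryllithium + DMF) adds to a 3-(methoxymethoxy)aryne, the new aryl anion then takes the neighbouring CONEt2 carbon as the ketone carbon, and work-up frees CHO and OH.
3. The ring A bromo amide comes from one-fold Br–Li exchange and prenylation of a symmetric 2,6-dibromo-3,5-bis(methoxymethoxy)benzamide, made from methyl 3,5-dihydroxybenzoate.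
4. The ring B ortho-silylaryl triflate comes from carbamate-directed ortho-silylation and triflation of mono-MOM 4-chloroorcinol, made from orcinol.
5. Ring order: no ring is built. Both benzene rings are bought; ring A is finished first, ring B second. Only a transient seven-membered oxepine ring forms in the union step and is opened on work-up.

Assumption: the target SMILES has no stereocentre and no stereodefined double bond, so the compound is achiral and no enantioselective step is needed.

## Route

Step 1
Reactants: 1 methyl 3,5-dihydroxybenzoate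
Product: 2 methyl 3,5-bis(methoxymethoxy)benzoate
Conditions: NaH (2.3 equiv), DMF, 0 °C; MOMCl (2.4 equiv), 0 °C → rt
Reagents that add atoms: chloromethyl methyl ether (MOMCl), COCCl
Why: Williamson-type O-alkylation of both phenoxides by the very reactive α-chloro ether (MOM protection); the ester is untouched.

Step 2
Reactants: 2 methyl 3,5-bis(methoxymethoxy)benzoate
Product: 3 N,N-diethyl-3,5-bis(methoxymethoxy)benzamide
Conditions: Et2NH (3 equiv), i-PrMgCl (3 equiv), THF, −20 °C → rt
Reagents that add atoms: diethylamine, CCNCC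
Why: Bodroux-type aminolysis: Et2NMgCl made in the flask adds to the unhindered methyl ester and expels methoxide, giving a tertiary amide that tolerates organolithiums and later serves as the acyl donor.

Step 3
Reactants: 3 N,N-diethyl-3,5-bis(methoxymethoxy)benzamide
Product: 4 2,6-dibromo-N,N-diethyl-3,5-bis(methoxymethoxy)benzamide
Conditions: NBS (2.1 equiv), MeCN, 0 °C → rt
Reagents that add atoms: N-bromosuccinimide, O=C1CCC(=O)N1Br
Why: electrophilic aromatic bromination goes twice to the equivalent 2- and 6-positions (each para to one acetal oxygen and ortho to the other), as with 3,5-dialkoxybenzoates, and leaves the 4-position between the two OMOM groups.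

Step 4
Reactants: 4 2,6-dibromo-N,N-diethyl-3,5-bis(methoxymethoxy)benzamide
Product: 6 2-bromo-N,N-diethyl-3,5-bis(methoxymethoxy)-6-(3-methylbut-2-en-1-yl)benzamide, via aryllithium 5 (not isolated)
Conditions: n-BuLi (1.05 equiv), THF, −78 °C, 15 min; CuBr·SMe2 (10 mol %), prenyl bromide (1.5 equiv), −78 → 0 °C
Reagents that add atoms: 1-bromo-3-methylbut-2-ene (prenyl bromide), CC(C)=CCBr
Why: bromine–lithium exchange stops after one bromine (a second would need a dianion), which desymmetrises 4; copper-catalysed SN2 allylation of 5 with prenyl bromide gives the linear prenyl group.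

Step 5
Reactants: 7 orcinol (5-methylbenzene-1,3-diol)
Product: 8 4-chloro-5-methylbenzene-1,3-diol
Conditions: SO2Cl2 (1.0 equiv), Et2O, 0 °C → rt
Reagents that add atoms: sulfuryl chloride, O=S(=O)(Cl)Cl
Why: electrophilic aromatic chlorination at C4 (para to one OH, ortho to the other) is the expected main course for orcinol; one equivalent limits dichlorination.

Step 6
Reactants: 8 4-chloro-5-methylbenzene-1,3-diol
Product: 9 4-chloro-3-(methoxymethoxy)-5-methylphenol
Conditions: 8 (1.2 equiv), K2CO3 (1.0 equiv), acetone, 0 °C; MOMCl (1.0 equiv), 0 °C → rt; chromatography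
Reagents that add atoms: chloromethyl methyl ether (MOMCl), COCCl
Why: Williamson mono-alkylation: the OH ortho to chlorine is the more acidic by roughly one pKa unit, so with one equivalent of weak base its phenoxide is the main anion and captures the unselective, fast electrophile.

Step 7
Reactants: 9 4-chloro-3-(methoxymethoxy)-5-methylphenol
Product: 10 4-chloro-3-(methoxymethoxy)-5-methylphenyl N-(propan-2-yl)carbamate
Conditions: i-PrNCO (1.5 equiv), Et3N (20 mol %), CH2Cl2, rt
Reagents that add atoms: 2-isocyanatopropane (isopropyl isocyanate), CC(C)N=C=O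
Why: base-catalysed addition of the phenol to the isocyanate (carbamoylation) installs an ortho-directing group that can later be removed by E1cB elimination.

Step 8
Reactants: 10 4-chloro-3-(methoxymethoxy)-5-methylphenyl N-(propan-2-yl)carbamate
Product: 14 4-chloro-3-(methoxymethoxy)-5-methyl-2-(trimethylsilyl)phenyl N-(propan-2-yl)carbamate, via N-silyl carbamate 11 (not isolated), via ortho-lithiated carbamate 12 (not isolated), via C-silylated N-silyl carbamate 13 (not isolated)
Conditions: TBSOTf (1.1 equiv), TMEDA (1.1 equiv), Et2O, 0 °C → rt; n-BuLi (2.2 equiv), TMEDA (2.2 equiv), −78 °C; TMSCl (3 equiv), −78 °C → rt; aq. NaHSO4 work-up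
Reagents that add atoms: chlorotrimethylsilane, C[Si](C)(C)Cl
Why: directed ortho-metalation: with N–H masked as N–Si, lithiation occurs at the one position flanked by both directing groups (carbamate and OMOM), TMSCl traps the aryllithium, and the N-silyl group falls off on aqueous acid work-up.

Step 9
Reactants: 14 4-chloro-3-(methoxymethoxy)-5-methyl-2-(trimethylsilyl)phenyl N-(propan-2-yl)carbamate
Product: 16 4-chloro-3-(methoxymethoxy)-5-methyl-2-(trimethylsilyl)phenyl trifluoromethanesulfonate, via silyl phenol 15 (not isolated)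
Conditions: DBU (1.5 equiv), Et2NH (1.2 equiv), MeCN, 40 °C; PhNTf2 (1.5 equiv), rt
Reagents that add atoms: N-phenylbis(trifluoromethanesulfonimide) (PhNTf2), O=S(=O)(N(c1ccccc1)S(=O)(=O)C(F)(F)F)C(F)(F)F
Why: E1cB cleavage of the N–H carbamate (the isocyanate is scavenged by Et2NH as a urea) frees phenoxide 15, which is sulfonylated in the same pot to the ortho-silylaryl triflate (Kobayashi-type aryne precursor).

Step 10
Reactants: 6 2-bromo-N,N-diethyl-3,5-bis(methoxymethoxy)-6-(3-methylbut-2-en-1-yl)benzamide, 16 4-chloro-3-(methoxymethoxy)-5-methyl-2-(trimethylsilyl)phenyl trifluoromethanesulfonate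
Product: 21 2-[3-chloro-6-hydroxy-2-(methoxymethoxy)-4-methylbenzoyl]-4,6-bis(methoxymethoxy)-3-(3-methylbut-2-en-1-yl)benzaldehyde, via aryllithium 17 (not isolated), via lithium amino alkoxide 18 (not isolated), via aryne 19 (not isolated), via cyclic amino alkoxide 20 (not isolated)
Conditions: 6, n-BuLi (1.05 equiv), THF, −78 °C, 5 min; DMF (1.0 equiv), −78 °C, 20 min; 16 (1.5 equiv), CsF (4 equiv), 18-crown-6 (2 equiv), −78 → 23 °C; then 0.5 M HCl (aq.), 0 °C → rt, 30 min
Reagents that add atoms: N,N-dimethylformamide, CN(C)C=O; water, O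
Why: Proposed new method: an aryne oxy-acylation in which the lithium α-amino alkoxide 18 (the ordinary tetrahedral adduct of an aryllithium with DMF, stable in THF until hydrolysed) serves as the oxygen nucleophile. Fluoride unmasks aryne 19 from 16, and the alkoxide oxygen adds to the aryne carbon remote from OMOM (the standard regiochemistry of 3-alkoxyarynes, which puts the carbanion next to the inductively stabilising oxygen), making the ring B aryl–O bond. The new aryl anion, with no proton source at hand, attacks the neighbouring diethylamide through a seven-membered transition state to give 20 (transient stereocentres, formed as a mixture). Dilute acid then collapses both aminal carbons to ketone, aldehyde and phenol. The closest known reactions are the fluoride-induced insertion of arynes into the C–O bond of carboxylic acids to give ortho-hydroxyaryl ketones, the aryne/salicylate annulation to xanthones, and Parham-type cyclisations of aryl anions onto tertiary amides; an α-amino alkoxide as the O-nucleophile combined with a seven-membered amide acyl transfer has not been shown.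

Step 11
Reactants: 21 2-[3-chloro-6-hydroxy-2-(methoxymethoxy)-4-methylbenzoyl]-4,6-bis(methoxymethoxy)-3-(3-methylbut-2-en-1-yl)benzaldehyde
Product: 22 pestalone E, 2-(3-chloro-2,6-dihydroxy-4-methylbenzoyl)-4,6-dihydroxy-3-(3-methylbut-2-en-1-yl)benzaldehyde
Conditions: 3 M HCl (aq.), THF/i-PrOH, 40 °C, monitored closely; neutral work-up, no base or amine
Reagents that add atoms: none
Why: acid-catalysed hydrolysis of the three aryl MOM acetals is far faster than protonation of the trisubstituted alkene at this acidity and temperature; no stereocentre is present or created.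

## Compound list

1 | methyl 3,5-dihydroxybenzoate | COC(=O)c1cc(O)cc(O)c1 | starting material
2 | methyl 3,5-bis(methoxymethoxy)benzoate | COCOc1cc(OCOC)cc(c1)C(=O)OC | intermediate
3 | N,N-diethyl-3,5-bis(methoxymethoxy)benzamide | CCN(CC)C(=O)c1cc(OCOC)cc(OCOC)c1 | intermediate
4 | 2,6-dibromo-N,N-diethyl-3,5-bis(methoxymethoxy)benzamide | CCN(CC)C(=O)c1c(Br)c(OCOC)cc(OCOC)c1Br | intermediate
5 | [3-bromo-2-(diethylcarbamoyl)-4,6-bis(methoxymethoxy)phenyl]lithium (not isolated) | CCN(CC)C(=O)c1c(Br)c(OCOC)cc(OCOC)c1[Li] | intermediate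
6 | 2-bromo-N,N-diethyl-3,5-bis(methoxymethoxy)-6-(3-methylbut-2-en-1-yl)benzamide | CCN(CC)C(=O)c1c(Br)c(OCOC)cc(OCOC)c1CC=C(C)C | intermediate
7 | orcinol (5-methylbenzene-1,3-diol) | Cc1cc(O)cc(O)c1 | starting material
8 | 4-chloro-5-methylbenzene-1,3-diol | Cc1cc(O)cc(O)c1Cl | intermediate
9 | 4-chloro-3-(methoxymethoxy)-5-methylphenol (MOM on the oxygen next to chlorine) | Cc1cc(O)cc(OCOC)c1Cl | intermediate
10 | 4-chloro-3-(methoxymethoxy)-5-methylphenyl N-(propan-2-yl)carbamate | Cc1cc(OC(=O)NC(C)C)cc(OCOC)c1Cl | intermediate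
11 | 4-chloro-3-(methoxymethoxy)-5-methylphenyl N-[tert-butyl(dimethyl)silyl]-N-(propan-2-yl)carbamate (not isolated) | Cc1cc(OC(=O)N(C(C)C)[Si](C)(C)C(C)(C)C)cc(OCOC)c1Cl | intermediate
12 | 2-lithio derivative of 11, lithium between the carbamate oxygen and OMOM (not isolated) | Cc1cc(OC(=O)N(C(C)C)[Si](C)(C)C(C)(C)C)c([Li])c(OCOC)c1Cl | intermediate
13 | 4-chloro-3-(methoxymethoxy)-5-methyl-2-(trimethylsilyl)phenyl N-[tert-butyl(dimethyl)silyl]-N-(propan-2-yl)carbamate (not isolated) | Cc1cc(OC(=O)N(C(C)C)[Si](C)(C)C(C)(C)C)c([Si](C)(C)C)c(OCOC)c1Cl | intermediate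
14 | 4-chloro-3-(methoxymethoxy)-5-methyl-2-(trimethylsilyl)phenyl N-(propan-2-yl)carbamate | Cc1cc(OC(=O)NC(C)C)c([Si](C)(C)C)c(OCOC)c1Cl | intermediate
15 | 4-chloro-3-(methoxymethoxy)-5-methyl-2-(trimethylsilyl)phenol, present as its DBU-H phenoxide (not isolated) | Cc1cc(O)c([Si](C)(C)C)c(OCOC)c1Cl | intermediate
16 | 4-chloro-3-(methoxymethoxy)-5-methyl-2-(trimethylsilyl)phenyl trifluoromethanesulfonate | Cc1cc(OS(=O)(=O)C(F)(F)F)c([Si](C)(C)C)c(OCOC)c1Cl | intermediate
17 | [2-(diethylcarbamoyl)-4,6-bis(methoxymethoxy)-3-(3-methylbut-2-en-1-yl)phenyl]lithium (not isolated) | CCN(CC)C(=O)c1c([Li])c(OCOC)cc(OCOC)c1CC=C(C)C | intermediate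
18 | lithium [2-(diethylcarbamoyl)-4,6-bis(methoxymethoxy)-3-(3-methylbut-2-en-1-yl)phenyl](dimethylamino)methanolate, racemic (not isolated) | CCN(CC)C(=O)c1c(C(O[Li])N(C)C)c(OCOC)cc(OCOC)c1CC=C(C)C | intermediate
19 | 4-chloro-3-(methoxymethoxy)-5-methylbenzyne (1,2-didehydrobenzene; not isolated) | CC1=CC#CC(OCOC)=C1Cl | intermediate
20 | lithium 2-chloro-11-(diethylamino)-6-(dimethylamino)-1,7,9-tris(methoxymethoxy)-3-methyl-10-(3-methylbut-2-en-1-yl)-6,11-dihydrodibenzo[b,e]oxepin-11-olate, mixture of diastereomers (not isolated) | CCN(CC)C1(O[Li])c2c(CC=C(C)C)c(OCOC)cc(OCOC)c2C(N(C)C)Oc2cc(C)c(Cl)c(OCOC)c21 | intermediate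
21 | 2-[3-chloro-6-hydroxy-2-(methoxymethoxy)-4-methylbenzoyl]-4,6-bis(methoxymethoxy)-3-(3-methylbut-2-en-1-yl)benzaldehyde | O=Cc1c(OCOC)cc(OCOC)c(CC=C(C)C)c1C(=O)c1c(O)cc(C)c(Cl)c1OCOC | intermediate
22 | pestalone E, 2-(3-chloro-2,6-dihydroxy-4-methylbenzoyl)-4,6-dihydroxy-3-(3-methylbut-2-en-1-yl)benzaldehyde (achiral) | CC(C)=CCc1c(O)cc(O)c(C=O)c1C(=O)c1c(O)cc(C)c(Cl)c1O | target

## Step count and risks

Total step count: 11.
Longest linear sequence: 7 steps (steps 5, 6, 7, 8, 9, 10, 11, from orcinol). The ring A branch (steps 1 to 4) joins at step 10.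

Three steps most likely to fail:

**Step 10 (the proposed new step).** Three things can go wrong:
- The dimethylamino nitrogen of 18 may compete with the alkoxide oxygen for the aryne.
- The aryl anion may be quenched before it reaches the hindered, twisted diethylamide; that returns the ring A aldehyde amide and the ring B phenol after work-up.
- Excess DMF can trap the aryl anion, hence exactly one equivalent.

Fallback, known chemistry only, setting out from 6 and 8 and coming back at 22: 8 is protected on both oxygens (NaH, MOMCl, DMF) to give 2-chloro-1,5-bis(methoxymethoxy)-3-methylbenzene F1. Separately, Br–Li exchange of 6 (n-BuLi, THF, −78 °C) and quenching with paraformaldehyde gives N,N-diethyl-2-(hydroxymethyl)-3,5-bis(methoxymethoxy)-6-(3-methylbut-2-en-1-yl)benzamide F2. F2 lactonises on warming with a little AcOH in toluene to 4,6-bis(methoxymethoxy)-7-(3-methylbut-2-en-1-yl)-2-benzofuran-1(3H)-one F3, the standard benzamide-to-phthalide route. Directed ortho-metalation of F1 between its two OMOM groups (n-BuLi, THF, 0 °C) gives [3-chloro-2,6-bis(methoxymethoxy)-4-methylphenyl]lithium F4. F4 adds once to the lactone carbonyl of F3 at −78 °C to give [3-chloro-2,6-bis(methoxymethoxy)-4-methylphenyl][2-(hydroxymethyl)-3,5-bis(methoxymethoxy)-6-(3-methylbut-2-en-1-yl)phenyl]methanone F5, in equilibrium with its lactol. MnO2 in CH2Cl2 oxidises the benzylic alcohol to 2-[3-chloro-2,6-bis(methoxymethoxy)-4-methylbenzoyl]-4,6-bis(methoxymethoxy)-3-(3-methylbut-2-en-1-yl)benzaldehyde F6. F6 is deprotected under the conditions of step 11 to give 22. Here the ring union is a plain aryllithium addition to a lactone.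

**Step 11.** Acid can cyclise the prenyl group onto the neighbouring free phenol (chroman), and the ortho-aroylbenzaldehyde isomerises to a phthalide lactone when exposed to base or amines.

Fallback, setting out from 21 and coming back at 22: non-hydrolytic acetal-to-silyl exchange with TMSOTf and 2,2'-bipyridyl in CH2Cl2 (0 °C → rt) turns the three aryl MOM ethers and the free phenol into silyl ethers, giving 2-[3-chloro-4-methyl-2,6-bis(trimethylsilyloxy)benzoyl]-4,6-bis(trimethylsilyloxy)-3-(3-methylbut-2-en-1-yl)benzaldehyde F9. F9 loses its silyl groups on stirring with water in THF at rt to give 22, with no free protic acid ever meeting the prenyl phenol.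

**Step 6.** The pKa-based preference may give a regioisomer mixture plus bis-ether; only the isomer with MOM next to chlorine gives an aryne whose regiochemistry is controlled by OMOM alone.

Fallback, setting out from 8 and coming back at 9: steric differentiation in place of acidity. TBSCl (1.0 equiv) and imidazole at −20 °C silylate the less hindered hydroxyl to give 5-{[tert-butyl(dimethyl)silyl]oxy}-2-chloro-3-methylphenol F7. MOMCl and i-Pr2NEt then protect the remaining hydroxyl next to chlorine to give tert-butyl[4-chloro-3-(methoxymethoxy)-5-methylphenoxy]dimethylsilane F8. TBAF in THF removes the silyl group to give 9.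

Further compounds
F1 | step 10 | 2-chloro-1,5-bis(methoxymethoxy)-3-methylbenzene | Cc1cc(OCOC)cc(OCOC)c1Cl
F2 | step 10 | N,N-diethyl-2-(hydroxymethyl)-3,5-bis(methoxymethoxy)-6-(3-methylbut-2-en-1-yl)benzamide | CCN(CC)C(=O)c1c(CO)c(OCOC)cc(OCOC)c1CC=C(C)C
F3 | step 10 | 4,6-bis(methoxymethoxy)-7-(3-methylbut-2-en-1-yl)-2-benzofuran-1(3H)-one | O=C1OCc2c(OCOC)cc(OCOC)c(CC=C(C)C)c12
F4 | step 10 | [3-chloro-2,6-bis(methoxymethoxy)-4-methylphenyl]lithium | Cc1cc(OCOC)c([Li])c(OCOC)c1Cl
F5 | step 10 | [3-chloro-2,6-bis(methoxymethoxy)-4-methylphenyl][2-(hydroxymethyl)-3,5-bis(methoxymethoxy)-6-(3-methylbut-2-en-1-yl)phenyl]methanone | OCc1c(OCOC)cc(OCOC)c(CC=C(C)C)c1C(=O)c1c(OCOC)cc(C)c(Cl)c1OCOC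
F6 | step 10 | 2-[3-chloro-2,6-bis(methoxymethoxy)-4-methylbenzoyl]-4,6-bis(methoxymethoxy)-3-(3-methylbut-2-en-1-yl)benzaldehyde | O=Cc1c(OCOC)cc(OCOC)c(CC=C(C)C)c1C(=O)c1c(OCOC)cc(C)c(Cl)c1OCOC
F7 | step 6 | 5-{[tert-butyl(dimethyl)silyl]oxy}-2-chloro-3-methylphenol | Cc1cc(O[Si](C)(C)C(C)(C)C)cc(O)c1Cl
F8 | step 6 | tert-butyl[4-chloro-3-(methoxymethoxy)-5-methylphenoxy]dimethylsilane | Cc1cc(O[Si](C)(C)C(C)(C)C)cc(OCOC)c1Cl
F9 | step 11 | 2-[3-chloro-4-methyl-2,6-bis(trimethylsilyloxy)benzoyl]-4,6-bis(trimethylsilyloxy)-3-(3-methylbut-2-en-1-yl)benzaldehyde | O=Cc1c(O[Si](C)(C)C)cc(O[Si](C)(C)C)c(CC=C(C)C)c1C(=O)c1c(O[Si](C)(C)C)cc(C)c(Cl)c1O[Si](C)(C)C
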